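**Retrosynthetic overview**

- The route rests on C2 of the indoxyl: a fully substituted carbon that is α to the C3 ketone and bonded to N1 of the five-membered ring B (fused to benzo ring A). It carries two identical indol-3-yl groups, so it is not a stereocentre.
- N1–C2 is disconnected last, and ring B is the only ring the route forms: Smalley azide–enolate cyclisation of 1-(2-azidophenyl)-2,2-bis(1H-indol-3-yl)ethanone. Both indole ring systems are bought.
- Both C2–C3' bonds come from an acid-catalysed double Friedel–Crafts reaction of two indoles at the aldehyde carbon of (2-azidophenyl)glyoxal.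
- The glyoxal comes from 2'-aminoacetophenone by diazotisation/azidation and a DMSO/HBr oxidation at 55 °C, chosen because an ortho-azidoaryl ketone should not outlast a refluxing SeO2 oxidation.
- The indole N–H groups stay free: N-carbamates would not survive the alkoxide base of the ring closure and are not needed, since the methine is the only enolisable position.

Key step: step 4

Remark: the arylglyoxal is assumed to be collected as its gem-diol after aqueous work-up; hydrate and free aldehyde serve alike in step 3. All azides are kept at or below 55 °C and away from light.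

**Step 1**
Reactants: 1 2'-aminoacetophenone
Product: 3 2'-azidoacetophenone [1-(2-azidophenyl)ethanone], via 2-acetylbenzenediazonium chloride 2 (not isolated)
Conditions: NaNO2, 6 M aq. HCl, 0 °C; then NaN3, H2O, 0 °C → rt
Reagents that add atoms: sodium nitrite, O=N[O-].[Na+]; sodium azide, [N-]=[N+]=[N-].[Na+]
Why: Diazotisation of the aniline and capture of the diazonium ion by azide with loss of N2 is the standard Sandmeyer-type azidation of an arylamine, and the ortho-acetyl group is inert at 0 °C.

**Step 2**
Reactants: 3 2'-azidoacetophenone
Product: 6 (2-azidophenyl)glyoxal hydrate [1-(2-azidophenyl)-2,2-dihydroxyethanone], via 2-azidophenacyl bromide 4 (not isolated), via 2-azidophenylglyoxal 5 (not isolated)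
Conditions: 48% aq. HBr (3 equiv), DMSO, 55 °C, N2 sweep; then ice/H2O
Reagents that add atoms: dimethyl sulfoxide, CS(C)=O; water, O
Why: The DMSO/HBr oxidation of an aryl methyl ketone (α-bromination by Br2 formed in the flask, then Kornblum oxidation of the phenacyl bromide by DMSO) runs at 55 °C, where loss of N2 from the ortho-azido ketone to the anthranil should still be slow, and the electron-poor azidoarene should resist ring bromination.

**Step 3**
Reactants: 6 (2-azidophenyl)glyoxal hydrate; 7 indole (2.1 equiv)
Product: 9 1-(2-azidophenyl)-2,2-bis(1H-indol-3-yl)ethanone, via mono-indolyl carbinol 8 (not isolated)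
Conditions: TsOH·H2O (10 mol%), MeCN, rt, N2, dark
Reagents that add atoms: none
Why: In this bis(indolyl)methane-type double Friedel–Crafts reaction, indole C3 adds to the aldehyde carbon (more electrophilic than the aryl ketone), the protonated indol-3-yl carbinol loses water, and a second indole is alkylated at C3, while the azide is untouched at room temperature.

**Step 4**
Reactants: 9 1-(2-azidophenyl)-2,2-bis(1H-indol-3-yl)ethanone
Product: 11 2,2-bis(1H-indol-3-yl)indolin-3-one [2,2-bis(3'-indolyl)indoxyl, the target], via potassium enolate 10 (not isolated)
Conditions: KOH (2 equiv), EtOH/THF, 0 °C → rt, Ar, dark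
Reagents that add atoms: none
Why: Base removes the single enolisable proton of 9, the methine flanked by the aryl ketone and two indol-3-yl groups, and the enolate carbon of 10 bonds to the aryl-bound nitrogen of the ortho azide as N2 departs, the indoxyl N–H arising by proton transfer from the solvent. This is the Smalley cyclisation of ortho-azidophenyl sec-alkyl ketones to 2,2-disubstituted indoxyls, here with two heteroaryl groups on the secondary carbon. Ring B closes as a five-membered ring by N1–C2 bond formation, with the enolate C=C inside the new ring and the breaking N–N2 bond outside it (5-exo with respect to the leaving group). No stereocentre is created, because C2 ends up with two identical indol-3-yl substituents. The step needs C-amination to win over O-attack (which would give only the weak N–O bond of an anthranil-type ring, the path of the neutral ketone on heating) and over aerobic oxidation of the electron-rich enolate; the fully substituted enolate cannot lie coplanar with the azidoarene, which should turn the C2 π lobe toward the azide, and working at or below room temperature under argon closes the thermal and oxidative channels. The indole N–H groups are deprotonated only reversibly and there is no second enolisable site, so no protection is required.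

**Compound list**

1 | 2'-aminoacetophenone | CC(=O)c1ccccc1N | starting material
2 | 2-acetylbenzenediazonium chloride | CC(=O)c1ccccc1[N+]#N.[Cl-] | intermediate (not isolated)
3 | 2'-azidoacetophenone | CC(=O)c1ccccc1N=[N+]=[N-] | intermediate
4 | 2-azidophenacyl bromide [1-(2-azidophenyl)-2-bromoethanone] | O=C(CBr)c1ccccc1N=[N+]=[N-] | intermediate (not isolated)
5 | 2-azidophenylglyoxal [2-(2-azidophenyl)-2-oxoacetaldehyde] | O=CC(=O)c1ccccc1N=[N+]=[N-] | intermediate (not isolated)
6 | (2-azidophenyl)glyoxal hydrate [1-(2-azidophenyl)-2,2-dihydroxyethanone] | OC(O)C(=O)c1ccccc1N=[N+]=[N-] | intermediate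
7 | indole | c1ccc2[nH]ccc2c1 | starting material
8 | mono-indolyl carbinol [1-(2-azidophenyl)-2-hydroxy-2-(1H-indol-3-yl)ethanone] | OC(C(=O)c1ccccc1N=[N+]=[N-])c1c[nH]c2ccccc12 | intermediate (not isolated)
9 | 1-(2-azidophenyl)-2,2-bis(1H-indol-3-yl)ethanone | [N-]=[N+]=Nc1ccccc1C(=O)C(c1c[nH]c2ccccc12)c1c[nH]c2ccccc12 | intermediate
10 | potassium enolate of 9 [potassium 1-(2-azidophenyl)-2,2-bis(1H-indol-3-yl)ethenolate] | [K+].[O-]C(=C(c1c[nH]c2ccccc12)c1c[nH]c2ccccc12)c1ccccc1N=[N+]=[N-] | intermediate (not isolated)
11 | 2,2-bis(1H-indol-3-yl)indolin-3-one [2,2-bis(3'-indolyl)indoxyl] | O=C1c2ccccc2NC1(c1c[nH]c2ccccc12)c1c[nH]c2ccccc12 | target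

Total step count: 4
Longest linear sequence: 4 steps (1 → 3 → 6 → 9 → 11; indole 7 enters in step 3)

**Steps most likely to fail, with fallbacks**

Step 4 (key step). What may go wrong: C–N bond formation at the crowded, cross-conjugated enolate may be slow, so that loss of N2 with oxygen participation or oxidation of the enolate takes over. The fallback sets out from 9 and comes back at 11, making the same N1–C2 bond with reversed polarity. Hydrogenation of the azide (H2, Pd/C, EtOAc, rt) should give 1-(2-aminophenyl)-2,2-bis(1H-indol-3-yl)ethanone F1. DDQ (1 equiv, CH2Cl2, 0 °C) should then abstract hydride from the doubly indolyl-activated methine and, after loss of an indole N–H proton, give the 3-alkylidene-3H-indole 1-(2-aminophenyl)-2-(1H-indol-3-yl)-2-(3H-indol-3-ylidene)ethanone F2. The ortho amino group adds to its exocyclic carbon (5-exo-trig conjugate addition that restores the indole) and gives 11.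

Step 2. What may go wrong: the azide may be lost during the oxidation, by acid- or bromine-induced decomposition or by slow cyclisation to the anthranil, or the methyl group may be over-brominated. The fallback postpones the azide: it sets out from indole 7 and a new starting material, 2'-nitroacetophenone F3, and comes back at 9. Riley oxidation (SeO2, dioxane/H2O, reflux), which the nitro group tolerates, should give (2-nitrophenyl)glyoxal hydrate F4. Condensation with 7 (2 equiv, TsOH·H2O cat., MeCN, rt) should give 2,2-bis(1H-indol-3-yl)-1-(2-nitrophenyl)ethanone F5. Hydrogenation (H2, Pd/C, EtOH/EtOAc, rt) should give 1-(2-aminophenyl)-2,2-bis(1H-indol-3-yl)ethanone F1, the amine also met in the fallback to step 4. Diazotisation with one equivalent of NaNO2 (aq. HCl/AcOH, 0 °C) should give 2-[2,2-bis(1H-indol-3-yl)acetyl]benzenediazonium chloride F6, and NaN3 at 0 °C then gives 9. Diazotisation of the aniline is expected to outpace nitrosation of the 3-substituted indoles at 0 °C.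

Step 3. What may go wrong: the condensation may stall after the first indole addition, or the acid may cause oligomerisation or air oxidation of the electron-rich bis(indolyl)methine. The fallback brings in the second indole only after ring B is closed; it sets out from 6 and 7 and comes back at 11. With one equivalent of indole and no acid (MeOH, rt) the reaction is stopped at carbinol 8, which is isolated. MnO2 (CH2Cl2, rt) should oxidise it to 1-(2-azidophenyl)-2-(1H-indol-3-yl)ethane-1,2-dione F7. PPh3 (toluene, rt → 50 °C) should convert the azide into the iminophosphorane 1-(1H-indol-3-yl)-2-[2-(triphenylphosphoranylideneamino)phenyl]ethane-1,2-dione F8. This closes by intramolecular aza-Wittig reaction on the indolyl ketone (the only carbonyl that gives a five-membered ring) to 2-(1H-indol-3-yl)-3H-indol-3-one F9. Acid-catalysed addition of indole 7 (TsOH·H2O cat., CH2Cl2, rt) to the C2=N bond of this indolone then gives 11.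

**Further compounds**

F1 | step 4 | 1-(2-aminophenyl)-2,2-bis(1H-indol-3-yl)ethanone | Nc1ccccc1C(=O)C(c1c[nH]c2ccccc12)c1c[nH]c2ccccc12
F2 | step 4 | 1-(2-aminophenyl)-2-(1H-indol-3-yl)-2-(3H-indol-3-ylidene)ethanone | Nc1ccccc1C(=O)C(c1c[nH]c2ccccc12)=C1C=Nc2ccccc12
F3 | step 2 | 2'-nitroacetophenone | CC(=O)c1ccccc1[N+](=O)[O-]
F4 | step 2 | (2-nitrophenyl)glyoxal hydrate [2,2-dihydroxy-1-(2-nitrophenyl)ethanone] | OC(O)C(=O)c1ccccc1[N+](=O)[O-]
F5 | step 2 | 2,2-bis(1H-indol-3-yl)-1-(2-nitrophenyl)ethanone | O=C(c1ccccc1[N+](=O)[O-])C(c1c[nH]c2ccccc12)c1c[nH]c2ccccc12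
F6 | step 2 | 2-[2,2-bis(1H-indol-3-yl)acetyl]benzenediazonium chloride | N#[N+]c1ccccc1C(=O)C(c1c[nH]c2ccccc12)c1c[nH]c2ccccc12.[Cl-]
F7 | step 3 | 1-(2-azidophenyl)-2-(1H-indol-3-yl)ethane-1,2-dione | O=C(C(=O)c1c[nH]c2ccccc12)c1ccccc1N=[N+]=[N-]
F8 | step 3 | 1-(1H-indol-3-yl)-2-[2-(triphenylphosphoranylideneamino)phenyl]ethane-1,2-dione | O=C(C(=O)c1c[nH]c2ccccc12)c1ccccc1N=P(c1ccccc1)(c1ccccc1)c1ccccc1
F9 | step 3 | 2-(1H-indol-3-yl)-3H-indol-3-one | O=C1C(c2c[nH]c3ccccc23)=Nc2ccccc12
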